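**Plan**

1. Numbering: ring A is the resorcinol ring (C-1 chain, O-2 and O-4 hydroxyls, C-5 1,1-dimethylallyl). Ring B is the chromene arene (C-1' chain, O-3' free OH, O-4' pyran oxygen, C-5' pyran carbon, C-6' prenyl). The chain is Cα (on ring A), Cβ, Cγ (on ring B).
2. Retrosynthesis: one operation cuts all three C5 units from carbon: C-5–CMe2 on ring A, C-6'–CH2 on ring B, and C-5'–CH= together with the pyran O–CMe2 bond. This leads back to the O-4 prenyl, O-3' prenyl and O-4' 1,1-dimethylpropargyl ethers of a bare 1,3-diarylpropane (11). The Cα carbonyl, the Cβ=Cγ double bond and the Cβ–Cγ aldol bond are then cut to give ketone 3 and aldehyde 7.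
3. Enabling feature: every C5 attachment carbon is ortho or para to a phenol oxygen, and the skeleton itself blocks the wrong exits. C-5 is ortho to O-4, whose para carbon C-1 carries the chain. C-5' is the only free ortho carbon of O-4'. C-6' is para to O-3' and is reached by Cope relay from both ortho carbons, C-2' and C-4'.
4. Forward: the three ethers are placed on two commercial monomers using the intrinsic acidity order of their hydroxyls, with no protecting group. The chain is joined by Claisen–Schmidt condensation and saturated without hydrogenation (zinc, then carbonyl removal assisted by the never-protected O-2 hydroxyl). The pyran ring and both C-bound C5 groups arise last, in one thermal cascade.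
5. Stereochemistry: the target has no stereocentre and no configured double bond; the E-enone of 8 is reduced away.

Key step: step 7

Remark: kazinol K as drawn is achiral, so "single enantiomer" is taken to mean the one constitution shown. "Prenyl" means 3-methylbut-2-en-1-yl throughout.

**Route**

Step 1
Reactants: 1 2,4-dihydroxyacetophenone; 2 prenyl bromide (1-bromo-3-methylbut-2-ene)
Product: 3 1-[2-hydroxy-4-(prenyloxy)phenyl]ethan-1-one
Conditions: K2CO3 (1.1 equiv), acetone, reflux
Reagents that add atoms: none
Why: Williamson ether synthesis; the 2-OH is hydrogen-bonded to the acetyl carbonyl and much less nucleophilic, so only the 4-OH (future O-4) should be alkylated.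

Step 2
Reactants: 4 3,4-dihydroxybenzaldehyde; 5 3-chloro-3-methylbut-1-yne
Product: 6 3-hydroxy-4-[(2-methylbut-3-yn-2-yl)oxy]benzaldehyde
Conditions: DBU (1.05 equiv), CuCl2·2H2O (1 mol %), MeCN, Ar, 0 °C to rt
Reagents that add atoms: none
Why: Copper-catalysed O-propargylation of a phenoxide with a tertiary propargylic chloride (through a copper allenylidene); one equivalent of base ionises only the 4-OH, which is para to the formyl group and the more acidic, so the ether should form at the future O-4'.

Step 3
Reactants: 6 3-hydroxy-4-[(2-methylbut-3-yn-2-yl)oxy]benzaldehyde; 2 prenyl bromide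
Product: 7 3-(prenyloxy)-4-[(2-methylbut-3-yn-2-yl)oxy]benzaldehyde
Conditions: K2CO3, DMF, rt
Reagents that add atoms: none
Why: Williamson ether synthesis on the one remaining phenol; at room temperature neither the aryl propargyl ether nor the new prenyl ether rearranges.

Step 4
Reactants: 3 1-[2-hydroxy-4-(prenyloxy)phenyl]ethan-1-one; 7 3-(prenyloxy)-4-[(2-methylbut-3-yn-2-yl)oxy]benzaldehyde
Product: 8 (E)-1-[2-hydroxy-4-(prenyloxy)phenyl]-3-{3-(prenyloxy)-4-[(2-methylbut-3-yn-2-yl)oxy]phenyl}prop-2-en-1-one
Conditions: KOH (50 % aq), EtOH, rt; AcOH quench at 0 °C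
Reagents that add atoms: none
Why: Claisen–Schmidt (crossed aldol) condensation; the aldehyde cannot enolise, the ethers and the terminal alkyne are stable to hydroxide, and E1cB dehydration gives the conjugated E-enone.

Step 5
Reactants: 8 the 2'-hydroxychalcone
Product: 9 1-[2-hydroxy-4-(prenyloxy)phenyl]-3-{3-(prenyloxy)-4-[(2-methylbut-3-yn-2-yl)oxy]phenyl}propan-1-one
Conditions: Zn dust, NH4Cl, EtOH/H2O, 70 °C
Reagents that add atoms: none
Why: Dissolving-metal conjugate reduction; zinc transfers electrons only to the low-lying π* of the aryl enone and ammonium chloride protonates the β-carbon and the enolate, while the isolated trisubstituted alkenes, the terminal alkyne and the aryl ketone should not be reduced under these near-neutral conditions.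

Step 6
Reactants: 9 the 2'-hydroxydihydrochalcone
Product: 11 5-(prenyloxy)-2-(3-{3-(prenyloxy)-4-[(2-methylbut-3-yn-2-yl)oxy]phenyl}propyl)phenol, via aryl ethyl carbonate 10 (not isolated)
Conditions: ClCO2Et, Et3N, THF, 0 °C; then NaBH4, THF/H2O, 0 °C to rt
Reagents that add atoms: none
Why: Reductive deoxygenation of an ortho-hydroxyaryl ketone through its aryl carbonate: borohydride reduces the ketone, the benzylic alkoxide takes the carbonate group over from O-2, 1,4-elimination of ethyl carbonate gives a transient ortho-quinone methide and a second hydride adds to its exocyclic carbon, a sequence in which the alkenes, the alkyne and the ethers take no part.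

Step 7
Reactants: 11 the diarylpropane tris-ether
Product: 13 kazinol K, via chromene bis-prenyl ether 12 (not isolated)
Conditions: o-dichlorobenzene (0.01 M, degassed), Ar, sealed tube, 140 °C, then 190 °C
Reagents that add atoms: none
Why: At 140 °C the O-4' aryl 1,1-dimethylpropargyl ether should undergo a propargyl Claisen [3,3] shift to C-5', followed by enolisation of the allenyl dienone, a [1,5]-H shift to an ortho-quinone methide and ring closure to 12; at 190 °C the O-4 prenyl ether should undergo an ortho-Claisen [3,3] shift to C-5 and the O-3' prenyl ether a Claisen [3,3] shift to C-2' or C-4' followed by a Cope [3,3] shift to C-6', each ending in tautomerisation to the phenol. The closest known reactions are the thermal conversion of aryl 1,1-dimethylpropargyl ethers into 2,2-dimethyl-2H-chromenes, the ortho-Claisen rearrangement of aryl prenyl ethers to 2-(1,1-dimethylallyl)phenols and the tandem para-Claisen–Cope rearrangement of aryl prenyl ethers to 4-prenylphenols. The only ring formed, the pyran, closes by a thermal oxa-6π electrocyclisation that makes the O–CMe2 bond, and no stereocentre arises. The chromene can only form at C-5' because the other ortho carbon of O-4', C-3', is oxygenated. On ring A the step needs C-5 over C-3: the para carbon C-1 carries the chain, so a para dienone can only revert, and C-3 lies between two oxygenated carbons and would have to take up a quaternary carbon, whereas C-5 is unhindered and para to the O-2 donor. On ring B the step needs C-6' over C-2': both ortho carbons of O-3' relay by Cope shift to the same para carbon, the C-4' dienone cannot enolise, the C-2' dienone is crowded between the chain and the new quaternary carbon, and high dilution in a non-basic solvent slows bimolecular enolisation so that the dienones can equilibrate and tautomerise from the less strained para dienone.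

**Compound list**

1 | 2,4-dihydroxyacetophenone | CC(=O)c1ccc(O)cc1O | starting material
2 | prenyl bromide (1-bromo-3-methylbut-2-ene) | CC(C)=CCBr | starting material
3 | 1-[2-hydroxy-4-(prenyloxy)phenyl]ethan-1-one | CC(=O)c1ccc(OCC=C(C)C)cc1O | intermediate
4 | 3,4-dihydroxybenzaldehyde | O=Cc1ccc(O)c(O)c1 | starting material
5 | 3-chloro-3-methylbut-1-yne | CC(C)(Cl)C#C | starting material
6 | 3-hydroxy-4-[(2-methylbut-3-yn-2-yl)oxy]benzaldehyde | O=Cc1ccc(OC(C)(C)C#C)c(O)c1 | intermediate
7 | 3-(prenyloxy)-4-[(2-methylbut-3-yn-2-yl)oxy]benzaldehyde | O=Cc1ccc(OC(C)(C)C#C)c(OCC=C(C)C)c1 | intermediate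
8 | (E)-1-[2-hydroxy-4-(prenyloxy)phenyl]-3-{3-(prenyloxy)-4-[(2-methylbut-3-yn-2-yl)oxy]phenyl}prop-2-en-1-one | O=C(/C=C/c1ccc(OC(C)(C)C#C)c(OCC=C(C)C)c1)c1ccc(OCC=C(C)C)cc1O | intermediate
9 | 1-[2-hydroxy-4-(prenyloxy)phenyl]-3-{3-(prenyloxy)-4-[(2-methylbut-3-yn-2-yl)oxy]phenyl}propan-1-one | O=C(CCc1ccc(OC(C)(C)C#C)c(OCC=C(C)C)c1)c1ccc(OCC=C(C)C)cc1O | intermediate
10 | ethyl 5-(prenyloxy)-2-(3-{3-(prenyloxy)-4-[(2-methylbut-3-yn-2-yl)oxy]phenyl}propanoyl)phenyl carbonate | CCOC(=O)Oc1cc(OCC=C(C)C)ccc1C(=O)CCc1ccc(OC(C)(C)C#C)c(OCC=C(C)C)c1 | intermediate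
11 | 5-(prenyloxy)-2-(3-{3-(prenyloxy)-4-[(2-methylbut-3-yn-2-yl)oxy]phenyl}propyl)phenol | Oc1cc(OCC=C(C)C)ccc1CCCc1ccc(OC(C)(C)C#C)c(OCC=C(C)C)c1 | intermediate
12 | 2-{3-[2,2-dimethyl-8-(prenyloxy)-2H-chromen-6-yl]propyl}-5-(prenyloxy)phenol | Oc1cc(OCC=C(C)C)ccc1CCCc1cc(OCC=C(C)C)c2OC(C)(C)C=Cc2c1 | intermediate
13 | kazinol K, 4-{3-[8-hydroxy-2,2-dimethyl-5-(3-methylbut-2-en-1-yl)-2H-chromen-6-yl]propyl}-6-(2-methylbut-3-en-2-yl)benzene-1,3-diol | C=CC(C)(C)c1cc(CCCc2cc(O)c3c(c2CC=C(C)C)C=CC(C)(C)O3)c(O)cc1O | target

**Step count and risks**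

Total step count: 7. Longest linear sequence: 6 (steps 2, 3, 4, 5, 6, 7 from 3,4-dihydroxybenzaldehyde).

Steps most likely to fail, riskiest first:

Step 7. The ortho dienone formed at C-2' of ring B may tautomerise before it undergoes the Cope shift, which would strand the C5 unit as a 1,1-dimethylallyl group at C-2'. Part of the ring A prenyl group may also migrate to C-3, and long heating may cause retro-ene loss of isoprene or abnormal Claisen isomerisation of the product. The fallback blocks C-2' with a removable bromine, so that both ortho carbons of O-3' are substituted and the para-Claisen–Cope path is the only one open. It sets out from 6 and comes back to the route at 13. Ortho-selective bromination of 6 (NBS, cat. i-Pr2NH, CH2Cl2, 0 °C; C-2 is the only free ortho carbon of the hydroxyl) should give 2-bromo-3-hydroxy-4-[(2-methylbut-3-yn-2-yl)oxy]benzaldehyde F1. Prenylation with 2 as in step 3 should give 2-bromo-3-(prenyloxy)-4-[(2-methylbut-3-yn-2-yl)oxy]benzaldehyde F2. Condensation with 3 as in step 4 should give the bromo chalcone F3, and zinc/ammonium chloride as in step 5, which leaves the aryl bromide alone, the bromo dihydrochalcone F4. Carbonate formation to the bromo aryl ethyl carbonate F5 (not isolated) and borohydride reduction as in step 6 should give the bromo diarylpropane tris-ether F6. Heating as in step 7 should pass through the bromo chromene bis-prenyl ether F7 (not isolated) to 2'-bromokazinol K F8. Radical hydrodebromination (Bu3SnH, AIBN, toluene, 90 °C) then returns to 13.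

Step 5. The zinc reduction may over-reduce the substrate, couple two enone radical anions at the β-carbon, or allow the 2'-hydroxychalcone to close to the flavanone in the warm aqueous medium. The fallback avoids the enone altogether and makes the Cα–Cβ bond by enolate alkylation. It sets out from 7 and comes back to the route at 9. Reduction of 7 (NaBH4, MeOH, 0 °C) should give [3-(prenyloxy)-4-[(2-methylbut-3-yn-2-yl)oxy]phenyl]methanol F9. Appel bromination (CBr4, PPh3, CH2Cl2, 0 °C) should give 4-(bromomethyl)-2-(prenyloxy)-1-[(2-methylbut-3-yn-2-yl)oxy]benzene F10, used at once. Double deprotonation of 3 (LDA, 2.2 equiv, THF, −78 °C) and alkylation of the methyl ketone enolate with F10 should give 9 directly.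

Step 2. Site selectivity between the two catechol hydroxyls may erode, double alkylation may occur with the hindered tertiary electrophile, or copper may oxidise the catechol. The fallback separates site differentiation from the hindered etherification by a temporary allyl group. It sets out from 4 and comes back to the route at 7. Mono-allylation of the more acidic 4-OH (allyl bromide, 1.0 equiv, NaHCO3, NaI, DMF, 40 °C) should give 3-hydroxy-4-(prop-2-en-1-yloxy)benzaldehyde F11. Prenylation with 2 (K2CO3, DMF, rt) should give 3-(prenyloxy)-4-(prop-2-en-1-yloxy)benzaldehyde F12. Palladium-catalysed deallylation (Pd(PPh3)4, morpholine, THF, rt), which ionises the unsubstituted allyl ether much faster than the prenyl ether, should give 4-hydroxy-3-(prenyloxy)benzaldehyde F13. Copper-catalysed propargylation of this single phenol with 5 (DBU, cat. CuCl2, MeCN) then gives 7.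

**Further compounds**

F1 | step 7 | 2-bromo-3-hydroxy-4-[(2-methylbut-3-yn-2-yl)oxy]benzaldehyde | O=Cc1ccc(OC(C)(C)C#C)c(O)c1Br
F2 | step 7 | 2-bromo-3-(prenyloxy)-4-[(2-methylbut-3-yn-2-yl)oxy]benzaldehyde | O=Cc1ccc(OC(C)(C)C#C)c(OCC=C(C)C)c1Br
F3 | step 7 | (E)-3-{2-bromo-3-(prenyloxy)-4-[(2-methylbut-3-yn-2-yl)oxy]phenyl}-1-[2-hydroxy-4-(prenyloxy)phenyl]prop-2-en-1-one | O=C(/C=C/c1ccc(OC(C)(C)C#C)c(OCC=C(C)C)c1Br)c1ccc(OCC=C(C)C)cc1O
F4 | step 7 | 3-{2-bromo-3-(prenyloxy)-4-[(2-methylbut-3-yn-2-yl)oxy]phenyl}-1-[2-hydroxy-4-(prenyloxy)phenyl]propan-1-one | O=C(CCc1ccc(OC(C)(C)C#C)c(OCC=C(C)C)c1Br)c1ccc(OCC=C(C)C)cc1O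
F5 | step 7 | 2-(3-{2-bromo-3-(prenyloxy)-4-[(2-methylbut-3-yn-2-yl)oxy]phenyl}propanoyl)-5-(prenyloxy)phenyl ethyl carbonate | CCOC(=O)Oc1cc(OCC=C(C)C)ccc1C(=O)CCc1ccc(OC(C)(C)C#C)c(OCC=C(C)C)c1Br
F6 | step 7 | 2-(3-{2-bromo-3-(prenyloxy)-4-[(2-methylbut-3-yn-2-yl)oxy]phenyl}propyl)-5-(prenyloxy)phenol | Oc1cc(OCC=C(C)C)ccc1CCCc1ccc(OC(C)(C)C#C)c(OCC=C(C)C)c1Br
F7 | step 7 | 2-{3-[7-bromo-2,2-dimethyl-8-(prenyloxy)-2H-chromen-6-yl]propyl}-5-(prenyloxy)phenol | Oc1cc(OCC=C(C)C)ccc1CCCc1cc2C=CC(C)(C)Oc2c(OCC=C(C)C)c1Br
F8 | step 7 | 2'-bromokazinol K, 4-{3-[7-bromo-8-hydroxy-2,2-dimethyl-5-(3-methylbut-2-en-1-yl)-2H-chromen-6-yl]propyl}-6-(2-methylbut-3-en-2-yl)benzene-1,3-diol | C=CC(C)(C)c1cc(CCCc2c(Br)c(O)c3c(c2CC=C(C)C)C=CC(C)(C)O3)c(O)cc1O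
F9 | step 5 | [3-(prenyloxy)-4-[(2-methylbut-3-yn-2-yl)oxy]phenyl]methanol | OCc1ccc(OC(C)(C)C#C)c(OCC=C(C)C)c1
F10 | step 5 | 4-(bromomethyl)-2-(prenyloxy)-1-[(2-methylbut-3-yn-2-yl)oxy]benzene | BrCc1ccc(OC(C)(C)C#C)c(OCC=C(C)C)c1
F11 | step 2 | 3-hydroxy-4-(prop-2-en-1-yloxy)benzaldehyde | O=Cc1ccc(OCC=C)c(O)c1
F12 | step 2 | 3-(prenyloxy)-4-(prop-2-en-1-yloxy)benzaldehyde | O=Cc1ccc(OCC=C)c(OCC=C(C)C)c1
F13 | step 2 | 4-hydroxy-3-(prenyloxy)benzaldehyde | O=Cc1ccc(O)c(OCC=C(C)C)c1
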